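**Plan** (skeleton atoms cited by labdane numbering)

- Retrosynthetic cuts, in order: the silyl ether and silylethyl ester; C8=C17 (methylenation of a C8 ketone) and C13=C14 (Wittig at a C13 ketone); the C9–C11 bond between a four-carbon side-chain unit (C11, C12, C13, C16 with its acetate) and the decalin; the C9–C10 bond of ring B; the C9–ester Claisen bond and the C5–C6 bond.
- Forward: ring A comes from ketoisophorone; its vinyl triflate is coupled with a propanoate unit and homologated to an allyl β-keto ester; ring B is closed onto ring A by Lewis-acid cyclisation; the side chain is joined at C9, the helper ester is expelled, and the two alkenes are installed.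
- Enabling feature: C9 of ring B lies between C8 (the future methylene carbon, carried as a ketone) and quaternary C10. With a temporary allyl ester on C9 it is the only doubly activated carbon of the decalin, and once the ester leaves it is an epimerisable α-keto methine.
- Stereochemistry: C2 from asymmetric transfer hydrogenation; C5 and C10 relayed from C2 in the chair-like closure of ring B (silyloxy equatorial, trans-decalin); C9 set after the union by protonation anti to the axial C10 methyl, so both C9 epimers of the adduct converge; C13=C14 geometry from the Wittig step.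

Key step: step 8

Remark on numbering: decalin C1–C10, C17 = exocyclic methylene carbon, C20 = angular methyl, side chain C11–C16; systematic names use decahydronaphthalene locants (C1 = labdane C9, C2 = C8, C4a = C5, C7 = C2, C8a = C10).

Remark (assumption): the sense of induction in step 1 is assigned by analogy with aryl ketones, the alkene taking the role of the arene, so the (R,R) ligand should give the 4R carbinol; should it prove opposite, the (S,S) complex is used.

**Step 1**
Reactants: 1 ketoisophorone (2,6,6-trimethylcyclohex-2-ene-1,4-dione)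
Product: 2 (4R)-4-hydroxy-2,6,6-trimethylcyclohex-2-en-1-one
Conditions: RuCl[(R,R)-TsDPEN](p-cymene) (1 mol%), HCO2H/Et3N (5:2), CH2Cl2, 25 °C
Reagents that add atoms: none
Why: Noyori asymmetric transfer hydrogenation should reduce only the unhindered conjugated C4 carbonyl (the C1 carbonyl is flanked by the gem-dimethyl carbon and the methyl-bearing alkene carbon) and set the carbinol as R through the usual alkene-over-arene orientation of the enone in the six-membered hydride-transfer transition state.

**Step 2**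
Reactants: 2 (4R)-4-hydroxy-2,6,6-trimethylcyclohex-2-en-1-one
Product: 3 (4R)-4-[(tert-butyldiphenylsilyl)oxy]-2,6,6-trimethylcyclohex-2-en-1-one
Conditions: t-BuPh2SiCl, imidazole, DMF, 25 °C
Reagents that add atoms: tert-butyl(chloro)diphenylsilane, CC(C)(C)[Si](Cl)(c1ccccc1)c1ccccc1
Why: Standard silyl ether protection of a secondary allylic alcohol; the bulky tert-butyldiphenylsilyl group is chosen because it must survive the Lewis acid of step 6 and anchor the ring A conformation there, and no stereocentre is touched.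

**Step 3**
Reactants: 3 (4R)-4-[(tert-butyldiphenylsilyl)oxy]-2,6,6-trimethylcyclohex-2-en-1-one
Product: 5 (4S)-4-[(tert-butyldiphenylsilyl)oxy]-2,6,6-trimethylcyclohex-1-en-1-yl trifluoromethanesulfonate, via lithium enolate 4 (not isolated)
Conditions: LiBH(s-Bu)3, THF, −78 °C; then PhNTf2, −78 to 0 °C
Reagents that add atoms: N-phenylbis(trifluoromethanesulfonimide), O=S(=O)(N(c1ccccc1)S(=O)(=O)C(F)(F)F)C(F)(F)F
Why: Conjugate reduction with enolate trapping (reductive triflation): the bulky borohydride should add 1,4 because the β-carbon carries only hydrogen while the carbonyl is shielded on both sides, and the regiodefined tetrasubstituted enolate is O-sulfonylated before it can equilibrate, which fixes the future C5=C10 double bond; the carbinol centre is untouched (its descriptor changes only through the priority rules).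

**Step 4**
Reactants: 5 (4S)-4-[(tert-butyldiphenylsilyl)oxy]-2,6,6-trimethylcyclohex-1-en-1-yl trifluoromethanesulfonate; 6 (3-ethoxy-3-oxopropyl)zinc bromide
Product: 7 ethyl 3-[(4S)-4-[(tert-butyldiphenylsilyl)oxy]-2,6,6-trimethylcyclohex-1-en-1-yl]propanoate
Conditions: PdCl2(dppf) (5 mol%), THF/NMP, 60 °C
Reagents that add atoms: none
Why: Negishi coupling of an enol triflate with a zinc homoenolate: oxidative addition of zerovalent palladium into 2,6,6-trimethylcyclohexenyl triflates is well precedented, the bidentate phosphine suppresses β-hydride elimination of the alkylpalladium species, and the ester-bearing organozinc tolerates the silyl ether.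

**Step 5**
Reactants: 7 ethyl 3-[(4S)-4-[(tert-butyldiphenylsilyl)oxy]-2,6,6-trimethylcyclohex-1-en-1-yl]propanoate; 8 prop-2-en-1-yl acetate (allyl acetate)
Product: 10 prop-2-en-1-yl 5-[(4S)-4-[(tert-butyldiphenylsilyl)oxy]-2,6,6-trimethylcyclohex-1-en-1-yl]-3-oxopentanoate, via lithium enolate of allyl acetate 9 (not isolated)
Conditions: LiN(i-Pr)2 (2.6 equiv), 8 (2.6 equiv), THF, −78 °C; then 7, −78 to −30 °C; aqueous work-up
Reagents that add atoms: none
Why: Crossed Claisen condensation: the preformed lithium enolate of allyl acetate (in excess, since the product is deprotonated as it forms) acylates on the unhindered ethyl ester and installs the allyl β-keto ester that serves as nucleophile in step 6, as activator of C9 in step 8 and as a traceless group in step 9.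

**Step 6**
Reactants: 10 prop-2-en-1-yl 5-[(4S)-4-[(tert-butyldiphenylsilyl)oxy]-2,6,6-trimethylcyclohex-1-en-1-yl]-3-oxopentanoate
Product: 11 prop-2-en-1-yl (4aR,7R,8aR)-7-[(tert-butyldiphenylsilyl)oxy]-5,5,8a-trimethyl-2-oxodecahydronaphthalene-1-carboxylate
Conditions: SnCl4 (1.5 equiv), CH2Cl2, −20 to 0 °C; aq. NaHCO3
Reagents that add atoms: none
Why: Lewis-acid-mediated cation–olefin cyclisation of an olefinic β-keto ester (6-endo closure of ring B by attack of the tin-bound enol carbon C9 on the tertiary C10 cation formed by protonation at C5): ring A should react through the half-chair with the silyloxy group pseudo-equatorial (the alternative is syn-axial to a C4 methyl), so that axial protonation at C5 and chair closure place H5 and the C10 methyl trans-diaxial and the silyloxy group equatorial, which relays the C2 configuration to C5 and C10, while C9 stays epimerisable.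

**Step 7**
Reactants: 12 but-2-yne-1,4-diyl diacetate
Product: 13 2-oxobutane-1,4-diyl diacetate
Conditions: AuCl(PPh3) (2 mol%), AgOTf (2 mol%), 1,4-dioxane/H2O, 60 °C
Reagents that add atoms: water, O
Why: Gold-catalysed alkyne hydration assisted by the neighbouring acetate carbonyl; the alkyne is symmetrical, so only one ketone can form.

**Step 8**
Reactants: 11 prop-2-en-1-yl (4aR,7R,8aR)-7-[(tert-butyldiphenylsilyl)oxy]-5,5,8a-trimethyl-2-oxodecahydronaphthalene-1-carboxylate; 13 2-oxobutane-1,4-diyl diacetate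
Product: 15 prop-2-en-1-yl (1S,4aR,7R,8aR)-1-[4-(acetyloxy)-3-oxobutyl]-7-[(tert-butyldiphenylsilyl)oxy]-5,5,8a-trimethyl-2-oxodecahydronaphthalene-1-carboxylate, via 2-oxobut-3-en-1-yl acetate 14 (not isolated)
Conditions: DBU (1.7 equiv), 13 (1.5 equiv, added slowly), CH2Cl2, −20 to 25 °C
Reagents that add atoms: none
Why: DBU first expels the β-acetoxy group of 13 (E1cB) to release the vinyl ketone 14 at low concentration and deprotonates 11 at C9, the one ring carbon acidified by both the C8 ketone and the allyl ester, so the union is regiospecific (C7 is not touched); the tetrasubstituted enolate then adds through carbon to the CH2 terminus of 14 and forms the C9–C11 bond. The closest known reaction type is the base-mediated Michael addition of cyclic β-keto esters to vinyl ketones released in situ from β-acyloxy or β-amino ketones (the first stage of a Robinson annulation). No ring is closed. The new quaternary centre C9 is controlled by the axial C10 methyl, which should direct the acceptor to the opposite face (chain trans to the methyl, as drawn for 15), but its configuration is immaterial because step 9 removes the ester and re-sets C9. The step needs C- over O-alkylation (secured by the soft, unhindered acceptor terminus), mono-addition (no α-hydrogen remains in 15) and no onward aldol closure (mild amidine base, low temperature, hindered C8 ketone).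

**Step 9**
Reactants: 15 prop-2-en-1-yl (1S,4aR,7R,8aR)-1-[4-(acetyloxy)-3-oxobutyl]-7-[(tert-butyldiphenylsilyl)oxy]-5,5,8a-trimethyl-2-oxodecahydronaphthalene-1-carboxylate
Product: 17 4-[(1S,4aR,7R,8aR)-7-[(tert-butyldiphenylsilyl)oxy]-5,5,8a-trimethyl-2-oxodecahydronaphthalen-1-yl]-2-oxobutyl acetate, via β-keto acid 16 (not isolated)
Conditions: Pd(OAc)2 (5 mol%), PPh3 (20 mol%), HCO2H, Et3N, THF, 25 to 45 °C
Reagents that add atoms: none
Why: Tsuji deallylation–decarboxylation: zerovalent palladium ionises the allyl ester, formate reduces the π-allyl unit to propene, and the β-keto acid loses CO2 through the C8–C9 enol, which should be protonated at C9 from the face opposite the axial C10 methyl so that the side chain ends equatorial and cis to that methyl; triethylamine equilibrates any C9 epimer to the same, thermodynamically preferred ketone, so both C9 epimers of 15 converge.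

**Step 10**
Reactants: 18 2-(trimethylsilyl)ethan-1-ol; 19 bromoacetyl bromide
Product: 20 2-(trimethylsilyl)ethyl bromoacetate
Conditions: pyridine, CH2Cl2, 0 °C
Reagents that add atoms: none
Why: Acylation of a primary alcohol by an acid bromide (esterification) with pyridine as acid scavenger.

**Step 11**
Reactants: 20 2-(trimethylsilyl)ethyl bromoacetate
Product: 22 2-(trimethylsilyl)ethyl (triphenyl-λ5-phosphanylidene)acetate, via phosphonium bromide 21 (not isolated)
Conditions: PPh3, toluene, 25 °C; then 1 M aq. NaOH, CH2Cl2, 0 °C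
Reagents that add atoms: triphenylphosphine, c1ccc(cc1)P(c1ccccc1)c1ccccc1
Why: Quaternisation of triphenylphosphine by the α-bromo ester (SN2) and deprotonation of the phosphonium salt give the stabilised Wittig ylide; the cold, brief hydroxide treatment should leave the silylethyl ester intact.

**Step 12**
Reactants: 17 4-[(1S,4aR,7R,8aR)-7-[(tert-butyldiphenylsilyl)oxy]-5,5,8a-trimethyl-2-oxodecahydronaphthalen-1-yl]-2-oxobutyl acetate; 22 2-(trimethylsilyl)ethyl (triphenyl-λ5-phosphanylidene)acetate
Product: 23 2-(trimethylsilyl)ethyl (2E)-3-[(acetyloxy)methyl]-5-[(1S,4aR,7R,8aR)-7-[(tert-butyldiphenylsilyl)oxy]-5,5,8a-trimethyl-2-oxodecahydronaphthalen-1-yl]pent-2-enoate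
Conditions: 22 (2 equiv), toluene, 90 °C
Reagents that add atoms: none
Why: Wittig olefination with a stabilised ylide: only the C13 ketone, activated by its α-acetoxy group, should react (the C8 ketone sits between C7 and the substituted C9 next to quaternary C10), and the ester should be placed anti to the acetoxymethyl group for dipole and steric reasons, as with other α-heteroatom-substituted ketones, that is cis to the C12 methylene as the target requires; a minor geometric isomer would be removed by chromatography.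

**Step 13**
Reactants: 23 2-(trimethylsilyl)ethyl (2E)-3-[(acetyloxy)methyl]-5-[(1S,4aR,7R,8aR)-7-[(tert-butyldiphenylsilyl)oxy]-5,5,8a-trimethyl-2-oxodecahydronaphthalen-1-yl]pent-2-enoate
Product: 24 2-(trimethylsilyl)ethyl (2E)-3-[(acetyloxy)methyl]-5-[(1R,4aR,7R,8aR)-7-[(tert-butyldiphenylsilyl)oxy]-5,5,8a-trimethyl-2-methylidenedecahydronaphthalen-1-yl]pent-2-enoate
Conditions: Zn, CH2Br2, TiCl4, THF/CH2Cl2, 0 to 25 °C
Reagents that add atoms: dibromomethane, BrCBr
Why: Takai–Lombardo methylenation: the non-basic zinc–titanium methylene reagent should convert the hindered, enolisable C8 ketone into the exocyclic alkene without epimerising C9 and without attacking the esters, the acetate or the silyl ether.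

**Step 14**
Reactants: 24 2-(trimethylsilyl)ethyl (2E)-3-[(acetyloxy)methyl]-5-[(1R,4aR,7R,8aR)-7-[(tert-butyldiphenylsilyl)oxy]-5,5,8a-trimethyl-2-methylidenedecahydronaphthalen-1-yl]pent-2-enoate
Product: 25 (2E)-3-[(acetyloxy)methyl]-5-[(1R,4aR,7R,8aR)-7-hydroxy-5,5,8a-trimethyl-2-methylidenedecahydronaphthalen-1-yl]pent-2-enoic acid
Conditions: Bu4NF (5 equiv), AcOH (2.5 equiv), THF, 0 to 25 °C
Reagents that add atoms: none
Why: Fluoride-induced desilylation: attack at silicon fragments the 2-(trimethylsilyl)ethyl ester (β-elimination to ethene and the carboxylate) and cleaves the silyl ether, while the acetic acid buffer keeps the medium non-basic so that the primary allylic acetate and the E-alkene should be preserved; no stereocentre is affected.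

**Compound list**

1 | ketoisophorone (2,6,6-trimethylcyclohex-2-ene-1,4-dione) | CC1=CC(=O)CC(C)(C)C1=O | starting material
2 | (4R)-4-hydroxy-2,6,6-trimethylcyclohex-2-en-1-one | O=C1C(C)(C)C[C@@H](O)C=C1C | intermediate
3 | (4R)-4-[(tert-butyldiphenylsilyl)oxy]-2,6,6-trimethylcyclohex-2-en-1-one | O=C1C(C)(C)C[C@@H](O[Si](c2ccccc2)(c2ccccc2)C(C)(C)C)C=C1C | intermediate
4 | lithium (4S)-4-[(tert-butyldiphenylsilyl)oxy]-2,6,6-trimethylcyclohex-1-en-1-olate | CC1=C([O-])C(C)(C)C[C@@H](O[Si](c2ccccc2)(c2ccccc2)C(C)(C)C)C1.[Li+] | intermediate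
5 | (4S)-4-[(tert-butyldiphenylsilyl)oxy]-2,6,6-trimethylcyclohex-1-en-1-yl trifluoromethanesulfonate | CC1=C(OS(=O)(=O)C(F)(F)F)C(C)(C)C[C@@H](O[Si](c2ccccc2)(c2ccccc2)C(C)(C)C)C1 | intermediate
6 | (3-ethoxy-3-oxopropyl)zinc bromide | CCOC(=O)CC[Zn]Br | starting material
7 | ethyl 3-[(4S)-4-[(tert-butyldiphenylsilyl)oxy]-2,6,6-trimethylcyclohex-1-en-1-yl]propanoate | CC1=C(CCC(=O)OCC)C(C)(C)C[C@@H](O[Si](c2ccccc2)(c2ccccc2)C(C)(C)C)C1 | intermediate
8 | prop-2-en-1-yl acetate (allyl acetate) | CC(=O)OCC=C | starting material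
9 | lithium 1-(prop-2-en-1-yloxy)ethen-1-olate | [Li+].[O-]C(=C)OCC=C | intermediate
10 | prop-2-en-1-yl 5-[(4S)-4-[(tert-butyldiphenylsilyl)oxy]-2,6,6-trimethylcyclohex-1-en-1-yl]-3-oxopentanoate | CC1=C(CCC(=O)CC(=O)OCC=C)C(C)(C)C[C@@H](O[Si](c2ccccc2)(c2ccccc2)C(C)(C)C)C1 | intermediate
11 | prop-2-en-1-yl (4aR,7R,8aR)-7-[(tert-butyldiphenylsilyl)oxy]-5,5,8a-trimethyl-2-oxodecahydronaphthalene-1-carboxylate (C1 epimers/enol tautomer) | O=C1CC[C@@H]2C(C)(C)C[C@@H](O[Si](c3ccccc3)(c3ccccc3)C(C)(C)C)C[C@@]2(C)C1C(=O)OCC=C | intermediate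
12 | but-2-yne-1,4-diyl diacetate | CC(=O)OCC#CCOC(C)=O | starting material
13 | 2-oxobutane-1,4-diyl diacetate | CC(=O)OCCC(=O)COC(C)=O | intermediate
14 | 2-oxobut-3-en-1-yl acetate | C=CC(=O)COC(C)=O | intermediate
15 | prop-2-en-1-yl (1S,4aR,7R,8aR)-1-[4-(acetyloxy)-3-oxobutyl]-7-[(tert-butyldiphenylsilyl)oxy]-5,5,8a-trimethyl-2-oxodecahydronaphthalene-1-carboxylate | O=C1CC[C@@H]2C(C)(C)C[C@@H](O[Si](c3ccccc3)(c3ccccc3)C(C)(C)C)C[C@@]2(C)[C@]1(CCC(=O)COC(C)=O)C(=O)OCC=C | intermediate
16 | (1S,4aR,7R,8aR)-1-[4-(acetyloxy)-3-oxobutyl]-7-[(tert-butyldiphenylsilyl)oxy]-5,5,8a-trimethyl-2-oxodecahydronaphthalene-1-carboxylic acid | O=C1CC[C@@H]2C(C)(C)C[C@@H](O[Si](c3ccccc3)(c3ccccc3)C(C)(C)C)C[C@@]2(C)[C@]1(CCC(=O)COC(C)=O)C(=O)O | intermediate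
17 | 4-[(1S,4aR,7R,8aR)-7-[(tert-butyldiphenylsilyl)oxy]-5,5,8a-trimethyl-2-oxodecahydronaphthalen-1-yl]-2-oxobutyl acetate | O=C1CC[C@@H]2C(C)(C)C[C@@H](O[Si](c3ccccc3)(c3ccccc3)C(C)(C)C)C[C@@]2(C)[C@@H]1CCC(=O)COC(C)=O | intermediate
18 | 2-(trimethylsilyl)ethan-1-ol | C[Si](C)(C)CCO | starting material
19 | bromoacetyl bromide | BrCC(Br)=O | starting material
20 | 2-(trimethylsilyl)ethyl bromoacetate | C[Si](C)(C)CCOC(=O)CBr | intermediate
21 | triphenyl{2-oxo-2-[2-(trimethylsilyl)ethoxy]ethyl}phosphonium bromide | C[Si](C)(C)CCOC(=O)C[P+](c1ccccc1)(c1ccccc1)c1ccccc1.[Br-] | intermediate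
22 | 2-(trimethylsilyl)ethyl (triphenyl-λ5-phosphanylidene)acetate | C[Si](C)(C)CCOC(=O)C=P(c1ccccc1)(c1ccccc1)c1ccccc1 | intermediate
23 | 2-(trimethylsilyl)ethyl (2E)-3-[(acetyloxy)methyl]-5-[(1S,4aR,7R,8aR)-7-[(tert-butyldiphenylsilyl)oxy]-5,5,8a-trimethyl-2-oxodecahydronaphthalen-1-yl]pent-2-enoate | O=C1CC[C@@H]2C(C)(C)C[C@@H](O[Si](c3ccccc3)(c3ccccc3)C(C)(C)C)C[C@@]2(C)[C@@H]1CC/C(=C\C(=O)OCC[Si](C)(C)C)COC(C)=O | intermediate
24 | 2-(trimethylsilyl)ethyl (2E)-3-[(acetyloxy)methyl]-5-[(1R,4aR,7R,8aR)-7-[(tert-butyldiphenylsilyl)oxy]-5,5,8a-trimethyl-2-methylidenedecahydronaphthalen-1-yl]pent-2-enoate | C=C1CC[C@@H]2C(C)(C)C[C@@H](O[Si](c3ccccc3)(c3ccccc3)C(C)(C)C)C[C@@]2(C)[C@@H]1CC/C(=C\C(=O)OCC[Si](C)(C)C)COC(C)=O | intermediate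
25 | (2E)-3-[(acetyloxy)methyl]-5-[(1R,4aR,7R,8aR)-7-hydroxy-5,5,8a-trimethyl-2-methylidenedecahydronaphthalen-1-yl]pent-2-enoic acid | C=C1CC[C@@H]2C(C)(C)C[C@@H](O)C[C@@]2(C)[C@@H]1CC/C(=C\C(=O)O)COC(C)=O | target

**Step count**

Total step count: 14. Longest linear sequence: 11 steps (steps 1–6, 8, 9, 12, 13, 14).

**Steps most likely to fail**

Step 8. The conjugate addition at C9, a fully substituted enolate carbon beside quaternary C10, may be slow or reversible, so that the released vinyl ketone is lost to oligomerisation or O-alkylation takes over. The fallback exchanges the order of union and ring closure. It sets out from 10 and 13. K2CO3 in acetone releases 14 from 13, and the unhindered acyclic β-keto ester adds to it to give the acyclic adduct prop-2-en-1-yl 6-(acetyloxy)-2-{3-[(4S)-4-[(tert-butyldiphenylsilyl)oxy]-2,6,6-trimethylcyclohex-1-en-1-yl]propanoyl}-5-oxohexanoate F1. SnCl4 in CH2Cl2 then closes ring B as in step 6, with the substituted enol carbon as terminating nucleophile, to give the quaternary keto ester prop-2-en-1-yl (4aR,7R,8aR)-1-[4-(acetyloxy)-3-oxobutyl]-7-[(tert-butyldiphenylsilyl)oxy]-5,5,8a-trimethyl-2-oxodecahydronaphthalene-1-carboxylate F2 as a mixture of C9 epimers. The conditions of step 9 should take F2 to 17, where the route is rejoined.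

Step 12. The Wittig reaction may show poor geometric selectivity, because the two groups on the C13 ketone (acetoxymethyl and the C12 methylene) are of similar size. The fallback replaces the acetate by a bulky silyl ether before the olefination and ends with an enzymatic acetylation. It sets out from 17. K2CO3 in methanol at 0 °C removes the acetate to give 4-[(1S,4aR,7R,8aR)-7-[(tert-butyldiphenylsilyl)oxy]-5,5,8a-trimethyl-2-oxodecahydronaphthalen-1-yl]-1-hydroxybutan-2-one F3. Silylation (t-BuPh2SiCl, imidazole) gives 1-[(tert-butyldiphenylsilyl)oxy]-4-[(1S,4aR,7R,8aR)-7-[(tert-butyldiphenylsilyl)oxy]-5,5,8a-trimethyl-2-oxodecahydronaphthalen-1-yl]butan-2-one F4. The Wittig reaction with 22 should then place the ester anti to the much larger silyloxymethyl group and give 2-(trimethylsilyl)ethyl (2E)-3-{[(tert-butyldiphenylsilyl)oxy]methyl}-5-[(1S,4aR,7R,8aR)-7-[(tert-butyldiphenylsilyl)oxy]-5,5,8a-trimethyl-2-oxodecahydronaphthalen-1-yl]pent-2-enoate F5. Methylenation as in step 13 gives 2-(trimethylsilyl)ethyl (2E)-3-{[(tert-butyldiphenylsilyl)oxy]methyl}-5-[(1R,4aR,7R,8aR)-7-[(tert-butyldiphenylsilyl)oxy]-5,5,8a-trimethyl-2-methylidenedecahydronaphthalen-1-yl]pent-2-enoate F6. Bu4NF in THF removes all three silicon groups to give (2E)-5-[(1R,4aR,7R,8aR)-7-hydroxy-5,5,8a-trimethyl-2-methylidenedecahydronaphthalen-1-yl]-3-(hydroxymethyl)pent-2-enoic acid F7; any residual Z isomer would lactonise to a neutral butenolide on acidification and be removed by acid–base extraction. A lipase (Candida antarctica lipase B, vinyl acetate, t-BuOMe) should acetylate only the primary allylic hydroxyl and rejoin the route at 25.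

Step 6. The Lewis acid may strip the silyl ether before ring closure, or the electron-withdrawing silyloxy group may make the cyclisation sluggish. The fallback carries the free hydroxyl through the ring closure. It sets out from 10. Bu4NF/AcOH gives prop-2-en-1-yl 5-[(4S)-4-hydroxy-2,6,6-trimethylcyclohex-1-en-1-yl]-3-oxopentanoate F8. SnCl4 cyclisation, with the hydroxyl held as an equatorial tin alkoxide, gives prop-2-en-1-yl (4aR,7R,8aR)-7-hydroxy-5,5,8a-trimethyl-2-oxodecahydronaphthalene-1-carboxylate F9. Silylation as in step 2 returns to the route at 11.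

**Further compounds**

F1 | step 8 | prop-2-en-1-yl 6-(acetyloxy)-2-{3-[(4S)-4-[(tert-butyldiphenylsilyl)oxy]-2,6,6-trimethylcyclohex-1-en-1-yl]propanoyl}-5-oxohexanoate | CC1=C(CCC(=O)C(CCC(=O)COC(C)=O)C(=O)OCC=C)C(C)(C)C[C@@H](O[Si](c2ccccc2)(c2ccccc2)C(C)(C)C)C1
F2 | step 8 | prop-2-en-1-yl (4aR,7R,8aR)-1-[4-(acetyloxy)-3-oxobutyl]-7-[(tert-butyldiphenylsilyl)oxy]-5,5,8a-trimethyl-2-oxodecahydronaphthalene-1-carboxylate (C1 epimers) | O=C1CC[C@@H]2C(C)(C)C[C@@H](O[Si](c3ccccc3)(c3ccccc3)C(C)(C)C)C[C@@]2(C)C1(CCC(=O)COC(C)=O)C(=O)OCC=C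
F3 | step 12 | 4-[(1S,4aR,7R,8aR)-7-[(tert-butyldiphenylsilyl)oxy]-5,5,8a-trimethyl-2-oxodecahydronaphthalen-1-yl]-1-hydroxybutan-2-one | O=C1CC[C@@H]2C(C)(C)C[C@@H](O[Si](c3ccccc3)(c3ccccc3)C(C)(C)C)C[C@@]2(C)[C@@H]1CCC(=O)CO
F4 | step 12 | 1-[(tert-butyldiphenylsilyl)oxy]-4-[(1S,4aR,7R,8aR)-7-[(tert-butyldiphenylsilyl)oxy]-5,5,8a-trimethyl-2-oxodecahydronaphthalen-1-yl]butan-2-one | O=C1CC[C@@H]2C(C)(C)C[C@@H](O[Si](c3ccccc3)(c3ccccc3)C(C)(C)C)C[C@@]2(C)[C@@H]1CCC(=O)CO[Si](c3ccccc3)(c3ccccc3)C(C)(C)C
F5 | step 12 | 2-(trimethylsilyl)ethyl (2E)-3-{[(tert-butyldiphenylsilyl)oxy]methyl}-5-[(1S,4aR,7R,8aR)-7-[(tert-butyldiphenylsilyl)oxy]-5,5,8a-trimethyl-2-oxodecahydronaphthalen-1-yl]pent-2-enoate | O=C1CC[C@@H]2C(C)(C)C[C@@H](O[Si](c3ccccc3)(c3ccccc3)C(C)(C)C)C[C@@]2(C)[C@@H]1CC/C(=C\C(=O)OCC[Si](C)(C)C)CO[Si](c3ccccc3)(c3ccccc3)C(C)(C)C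
F6 | step 12 | 2-(trimethylsilyl)ethyl (2E)-3-{[(tert-butyldiphenylsilyl)oxy]methyl}-5-[(1R,4aR,7R,8aR)-7-[(tert-butyldiphenylsilyl)oxy]-5,5,8a-trimethyl-2-methylidenedecahydronaphthalen-1-yl]pent-2-enoate | C=C1CC[C@@H]2C(C)(C)C[C@@H](O[Si](c3ccccc3)(c3ccccc3)C(C)(C)C)C[C@@]2(C)[C@@H]1CC/C(=C\C(=O)OCC[Si](C)(C)C)CO[Si](c3ccccc3)(c3ccccc3)C(C)(C)C
F7 | step 12 | (2E)-5-[(1R,4aR,7R,8aR)-7-hydroxy-5,5,8a-trimethyl-2-methylidenedecahydronaphthalen-1-yl]-3-(hydroxymethyl)pent-2-enoic acid | C=C1CC[C@@H]2C(C)(C)C[C@@H](O)C[C@@]2(C)[C@@H]1CC/C(=C\C(=O)O)CO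
F8 | step 6 | prop-2-en-1-yl 5-[(4S)-4-hydroxy-2,6,6-trimethylcyclohex-1-en-1-yl]-3-oxopentanoate | CC1=C(CCC(=O)CC(=O)OCC=C)C(C)(C)C[C@@H](O)C1
F9 | step 6 | prop-2-en-1-yl (4aR,7R,8aR)-7-hydroxy-5,5,8a-trimethyl-2-oxodecahydronaphthalene-1-carboxylate (C1 epimers/enol tautomer) | O=C1CC[C@@H]2C(C)(C)C[C@@H](O)C[C@@]2(C)C1C(=O)OCC=C
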